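**Assumption:** the target SMILES has no stereocentres or stereodescriptors, so juglanin A is treated as achiral. Any planar chirality of the cyclophane is unspecified and is not controlled; no stereoselective step is needed.

The route is a design proposal; none of it has been run, and step 6 is a new, untested transformation.

## Retrosynthetic overview

1. Juglanin A ⇐ acid unmasking of a macrocyclic aryl phosphinite / ketone ketal.
2. Macrocycle ⇐ new step: P(III)-directed, Rh-catalysed intramolecular anti-Markovnikov ortho-C–H hydroarylation of a terminal alkene. This forms the ring-B aryl–CH2 bond and the 15-membered ring in one event.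
3. Open precursor ⇐ Ullmann C–O coupling of an aryl iodide with C2-symmetric 2-methoxyresorcinol. The diaryl ether is made before the macrocycle.
4. Aryl iodide side chain ⇐ Claisen–Schmidt condensation of 3-iodo-4-methoxybenzaldehyde with hex-5-en-2-one, conjugate reduction, ketalisation.
5. Ring order: both benzene rings are bought; the only ring constructed is the 15-membered meta,para-cyclophane, last.

## Route

**Step 1**
Reactants: 1, 3-iodo-4-methoxybenzaldehyde; 2, hex-5-en-2-one (3 equiv)
Product: 3, (E)-1-(3-iodo-4-methoxyphenyl)hepta-1,6-dien-3-one
Conditions: 2 M aq. NaOH, EtOH, 0 °C → rt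
Reagents that add atoms: none
Why: Claisen–Schmidt crossed aldol condensation; hydroxide condenses the non-enolisable aldehyde at the less hindered methyl side of the ketone, and E1cB dehydration gives the conjugated E-enone (excess ketone limits bis-condensation).

**Step 2**
Reactants: 3, (E)-1-(3-iodo-4-methoxyphenyl)hepta-1,6-dien-3-one
Product: 4, 1-(3-iodo-4-methoxyphenyl)hept-6-en-3-one
Conditions: [(Ph3P)CuH]6 (5 mol %), PMHS, t-BuOH, toluene, rt; aq. NH4F work-up
Reagents that add atoms: none
Why: Stryker-type copper hydride conjugate reduction; Cu–H adds 1,4 to the enone only and leaves the isolated terminal alkene, the aryl iodide and the carbonyl untouched.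

**Step 3**
Reactants: 4, 1-(3-iodo-4-methoxyphenyl)hept-6-en-3-one
Product: 5, 2-(but-3-en-1-yl)-2-[2-(3-iodo-4-methoxyphenyl)ethyl]-1,3-dioxolane
Conditions: ethylene glycol (5 equiv), PPTS (10 mol %), toluene, reflux, Dean–Stark
Reagents that add atoms: ethylene glycol, OCCO
Why: acid-catalysed ketalisation driven by azeotropic water removal; the dioxolane protects the ketone from the Ullmann base and removes the conjugated-enone isomerisation sink in step 6.

**Step 4**
Reactants: 5, 2-(but-3-en-1-yl)-2-[2-(3-iodo-4-methoxyphenyl)ethyl]-1,3-dioxolane; 6, 2-methoxybenzene-1,3-diol (2-methoxyresorcinol, 3 equiv)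
Product: 7, 3-{5-[2-(2-(but-3-en-1-yl)-1,3-dioxolan-2-yl)ethyl]-2-methoxyphenoxy}-2-methoxyphenol
Conditions: CuI (10 mol %), picolinic acid (20 mol %), K3PO4, DMSO, 85 °C, Ar; neutral work-up
Reagents that add atoms: none
Why: Ullmann-type Cu(I)/picolinic acid diaryl ether coupling, suited to ortho-substituted partners; the two OH groups of 6 are equivalent, so excess diol gives the mono-aryl ether with no regiochemical issue, and ketal and alkene are base-stable.

**Step 5**
Reactants: 7, the diaryl ether phenol from step 4
Product: 8, 3-{5-[2-(2-(but-3-en-1-yl)-1,3-dioxolan-2-yl)ethyl]-2-methoxyphenoxy}-2-methoxyphenyl diisopropylphosphinite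
Conditions: i-Pr2PCl (1.1 equiv), Et3N, DMAP (cat.), toluene, 0 °C → rt, Ar; filter, use the solution directly
Reagents that add atoms: chlorodiisopropylphosphine, CC(C)P(Cl)C(C)C
Why: O-phosphinylation of the phenol with a P–Cl electrophile installs a traceless P(III) directing group on the oxygen flanking the only free ortho C–H of ring B.

**Step 6**
Reactants: 8, the aryl diisopropylphosphinite from step 5
Product: 9, the 15-membered meta,para-cyclophane, i.e. juglanin A carrying O–P(i-Pr)2 on the phenol oxygen and an ethylene ketal (1,3-dioxolane) at the ketone carbon
Conditions: [Rh(coe)2Cl]2 (5 mol %), o-xylene, 130 °C, syringe-pump addition of 8 over 12 h (final 2 mM), Ar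
Reagents that add atoms: none
Why: Proposed new method: a macrocyclising P(III)-directed ortho-C–H hydroarylation. The phosphinite binds Rh(I) and oxidative addition of the single ortho C–H (the other ortho site carries OMe) gives a five-membered aryl–Rh(III)–H rhodacycle. Reversible 1,2-insertion of the tethered terminal alkene into Rh–H gives a primary alkyl in a 16-membered rhodacycle, and C(sp2)–C(sp3) reductive elimination closes the 15-membered ring with linear (anti-Markovnikov) selectivity, because only the primary alkyl eliminates readily from the bulky i-Pr2P-ligated metal. Chain-walked internal alkenes are expected to funnel back through Rh–H, the ketal blocks walking into conjugation, and slow addition suppresses oligomers and keeps Rh from being saturated by phosphinite. The closest known reaction type is intermolecular Rh/Ru-catalysed ortho-alkylation of phenols with simple alkenes via cyclometalated aryl phosphites/phosphinites (Murai-type chelation-assisted hydroarylation), which has not been used to close a macrocycle.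

**Step 7**
Reactants: 9, the macrocyclic phosphinite ketal from step 6
Product: 10, juglanin A
Conditions: 2 M aq. HCl, THF–MeOH, 40 °C
Reagents that add atoms: water, O
Why: acid solvolysis cleaves the aryl O–P bond to free the phenol and hydrolyses the dioxolane to the ketone, while the diaryl ether and methyl ethers are inert. Steps 5–7 can be telescoped in one pot.

## Compound list

1 | 3-iodo-4-methoxybenzaldehyde | COc1ccc(C=O)cc1I | starting material
2 | hex-5-en-2-one | CC(=O)CCC=C | starting material
3 | (E)-1-(3-iodo-4-methoxyphenyl)hepta-1,6-dien-3-one | COc1ccc(/C=C/C(=O)CCC=C)cc1I | intermediate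
4 | 1-(3-iodo-4-methoxyphenyl)hept-6-en-3-one | COc1ccc(CCC(=O)CCC=C)cc1I | intermediate
5 | 2-(but-3-en-1-yl)-2-[2-(3-iodo-4-methoxyphenyl)ethyl]-1,3-dioxolane | COc1ccc(CCC2(CCC=C)OCCO2)cc1I | intermediate
6 | 2-methoxybenzene-1,3-diol (2-methoxyresorcinol) | COc1c(O)cccc1O | starting material
7 | 3-{5-[2-(2-(but-3-en-1-yl)-1,3-dioxolan-2-yl)ethyl]-2-methoxyphenoxy}-2-methoxyphenol | COc1ccc(CCC2(CCC=C)OCCO2)cc1Oc1cccc(O)c1OC | intermediate
8 | diisopropylphosphinite of phenol 7 | COc1ccc(CCC2(CCC=C)OCCO2)cc1Oc1cccc(OP(C(C)C)C(C)C)c1OC | intermediate
9 | juglanin A ethylene ketal, O-diisopropylphosphinite (15-membered cyclophane) | COc1ccc2cc1Oc1ccc(c(OP(C(C)C)C(C)C)c1OC)CCCCC3(CC2)OCCO3 | intermediate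
10 | juglanin A | COc1ccc2cc1Oc1ccc(c(O)c1OC)CCCCC(=O)CC2 | target

## Summary

Total step count: 7.
Longest linear sequence: 7 steps from 3-iodo-4-methoxybenzaldehyde (fully linear; 2 and 6 are purchased).

Three steps most likely to fail, with fallbacks:

1. **Step 6 (proposed new macrocyclising C–H hydroarylation).** Risks are alkene isomerisation, oligomerisation or branched closure. Fallback with known chemistry, closing the ring by metathesis instead:
   - ortho-formylate phenol 7 (MgCl2, Et3N, paraformaldehyde; exclusively ortho to OH, only one site free);
   - Wittig methylenation to the 2-vinylphenol;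
   - ring-closing metathesis with the butenyl arm (Grubbs II, high dilution);
   - H2, Pd/C, then aq. HCl to give 10.

2. **Step 4 (Ullmann coupling of two ortho-methoxy, electron-rich partners; mono-arylation of a diol).** Fallback: convert iodide 5 to its pinacol boronate (Miyaura borylation) and form the ether by Chan–Lam–Evans oxidative coupling with mono-TBS-protected 2-methoxyresorcinol (Cu(OAc)2, pyridine, air, rt), then TBAF.

3. **Step 1 (regioselectivity and over-condensation in the Claisen–Schmidt reaction).** Fallback that bypasses steps 1–2: C-alkylate methyl 3-oxohept-6-enoate (from methyl acetoacetate dianion and allyl bromide) with 3-iodo-4-methoxybenzyl bromide, then Krapcho decarboxylation to give ketone 4 directly.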